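**Retrosynthetic overview**
- The target flavonol comes from its 5-O-methyl, 2',4'-di-O-benzyl precursor by hydrogenolysis and then chelation-directed 5-O-demethylation.
- The 3-OH is introduced by epoxidation/isomerisation of the corresponding flavone; the pyranone (C) ring is the only ring built, by oxidative cyclisation of a 2'-hydroxychalcone.
- The chalcone comes from a crossed aldol (Claisen–Schmidt) condensation of 2-hydroxy-3,4,6-trimethoxyacetophenone with 2,4-bis(benzyloxy)-5-methoxybenzaldehyde; this forms the key C–C bond.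
- The acetophenone comes from 3,4,5-trimethoxyphenol (methylation, then Friedel–Crafts acetylation with ortho-demethylation). The aldehyde comes from isovanillin (benzylation, Dakin-type oxidation, benzylation, Vilsmeier formylation).
- Ring order: the A and B rings are bought as arenes; the C ring is closed after the aldol step.

Assumption: the target has no stereocentre (it is achiral), so "single enantiomer" means the compound itself; the only stereo element in the route is the E-alkene of the chalcone.

**Step 1**
Reactants: 1 3,4,5-trimethoxyphenol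
Product: 2 1,2,3,5-tetramethoxybenzene
Conditions: MeI, K2CO3, acetone, reflux
Reagents that add atoms: iodomethane CI
Why: Williamson ether synthesis (SN2 O-methylation of the phenoxide) on the only free OH; no stereocentre is formed.

**Step 2**
Reactants: 2 1,2,3,5-tetramethoxybenzene
Product: 4 1-(2-hydroxy-3,4,6-trimethoxyphenyl)ethanone, via tetramethoxyacetophenone 3 (not isolated)
Conditions: AcCl (1.2 equiv), AlCl3 (2.5 equiv), Et2O, 0 °C → rt, 24 h; then ice-water
Reagents that add atoms: acetyl chloride CC(Cl)=O
Why: Friedel–Crafts acylation at one of the two equivalent activated positions, then chelation-controlled AlCl3 cleavage of the most crowded ortho-methoxy group (flanked by acetyl and OMe), gives the hydrogen-bonded o-hydroxy ketone; no stereocentre.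

**Step 3**
Reactants: 5 isovanillin (3-hydroxy-4-methoxybenzaldehyde)
Product: 6 3-(benzyloxy)-4-methoxybenzaldehyde
Conditions: BnBr, K2CO3, DMF, 60 °C
Reagents that add atoms: benzyl bromide BrCc1ccccc1
Why: Williamson O-benzylation of the single phenol; the aldehyde is inert to carbonate.

**Step 4**
Reactants: 6 3-(benzyloxy)-4-methoxybenzaldehyde
Product: 8 3-(benzyloxy)-4-methoxyphenol, via aryl formate 7 (not isolated)
Conditions: mCPBA, CH2Cl2, 0 °C → rt; then K2CO3 (cat.), MeOH, rt
Reagents that add atoms: mCPBA OOC(=O)c1cccc(Cl)c1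
Why: Baeyer–Villiger (Dakin-type) oxidation, in which the electron-rich aryl group migrates to give the aryl formate, and this is transesterified by methanol to the phenol.

**Step 5**
Reactants: 8 3-(benzyloxy)-4-methoxyphenol
Product: 9 2,4-bis(benzyloxy)-1-methoxybenzene
Conditions: BnBr, K2CO3, DMF, 60 °C
Reagents that add atoms: benzyl bromide BrCc1ccccc1
Why: Williamson O-benzylation of the only free phenol.

**Step 6**
Reactants: 9 2,4-bis(benzyloxy)-1-methoxybenzene
Product: 11 2,4-bis(benzyloxy)-5-methoxybenzaldehyde, via iminium chloride 10 (not isolated)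
Conditions: POCl3, DMF, 0 °C → 70 °C; then ice-water, rt
Reagents that add atoms: N,N-dimethylformamide CN(C)C=O; water O
Why: Vilsmeier–Haack formylation goes to the position para to one benzyloxy and ortho to the other (the site between the two OBn groups is blocked sterically), and the iminium salt is hydrolysed to the aldehyde.

**Step 7**
Reactants: 4 1-(2-hydroxy-3,4,6-trimethoxyphenyl)ethanone; 11 2,4-bis(benzyloxy)-5-methoxybenzaldehyde
Product: 13 (E)-3-[2,4-bis(benzyloxy)-5-methoxyphenyl]-1-(2-hydroxy-3,4,6-trimethoxyphenyl)prop-2-en-1-one, via aldol adduct 12 (not isolated)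
Conditions: KOH (50% aq, 10 equiv), EtOH/THF, rt, 48 h; then cold 1 M HCl to pH 3
Reagents that add atoms: none
Why: Claisen–Schmidt crossed aldol condensation of the methyl ketone enolate with a non-enolisable aldehyde, followed by E1cB dehydration to the thermodynamically favoured E-enone; no stereocentre remains.

**Step 8**
Reactants: 13 (E)-3-[2,4-bis(benzyloxy)-5-methoxyphenyl]-1-(2-hydroxy-3,4,6-trimethoxyphenyl)prop-2-en-1-one
Product: 15 2-[2,4-bis(benzyloxy)-5-methoxyphenyl]-5,7,8-trimethoxy-4H-chromen-4-one, via flavanone 14 (not isolated)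
Conditions: I2 (0.1 equiv), DMSO, 120 °C, 2–4 h; then aq Na2S2O3
Reagents that add atoms: none
Why: Oxidative cyclisation of a 2'-hydroxychalcone: intramolecular oxa-Michael addition gives the flavanone, which is α-iodinated and loses HI, DMSO re-oxidising HI to I2; the flavanone stereocentre is destroyed.

**Step 9**
Reactants: 15 2-[2,4-bis(benzyloxy)-5-methoxyphenyl]-5,7,8-trimethoxy-4H-chromen-4-one
Product: 17 2-[2,4-bis(benzyloxy)-5-methoxyphenyl]-3-hydroxy-5,7,8-trimethoxy-4H-chromen-4-one, via epoxyflavanone 16 (not isolated)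
Conditions: DMDO (acetone solution, 3 equiv), CH2Cl2, 0 °C → rt; then p-TsOH·H2O (cat.), CH2Cl2, rt
Reagents that add atoms: dimethyldioxirane CC1(C)OO1
Why: Dimethyldioxirane epoxidation of the enol-ether-like C2=C3 bond, then acid-catalysed epoxide opening at C2 and loss of H-3, gives the aromatic 3-hydroxyflavone; no stereocentre remains.

**Step 10**
Reactants: 17 2-[2,4-bis(benzyloxy)-5-methoxyphenyl]-3-hydroxy-5,7,8-trimethoxy-4H-chromen-4-one
Product: 18 2-(2,4-dihydroxy-5-methoxyphenyl)-3-hydroxy-5,7,8-trimethoxy-4H-chromen-4-one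
Conditions: H2 (1 atm), 10% Pd/C, THF/MeOH, rt
Reagents that add atoms: none
Why: Catalytic hydrogenolysis cleaves both aryl benzyl ethers, while methyl ethers and the conjugated, tetrasubstituted C2=C3 bond of the flavonol are untouched under these mild conditions.

**Step 11**
Reactants: 18 2-(2,4-dihydroxy-5-methoxyphenyl)-3-hydroxy-5,7,8-trimethoxy-4H-chromen-4-one
Product: 19 2-(2,4-dihydroxy-5-methoxyphenyl)-3,5-dihydroxy-7,8-dimethoxy-4H-chromen-4-one (target)
Conditions: anhydrous AlCl3 (6 equiv), MeCN, 50 °C, monitored by HPLC; then dilute aqueous acid, 50 °C, 30 min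
Reagents that add atoms: none
Why: Chelation-directed Lewis-acid ether cleavage: aluminium bound between the C4 carbonyl and the peri 5-OMe activates only that methyl group for chloride attack, so the 7-, 8- and 5'-methyl ethers are kept.

**Compound list**

1 | 3,4,5-trimethoxyphenol | COc1cc(O)cc(OC)c1OC | starting material
2 | 1,2,3,5-tetramethoxybenzene | COc1cc(OC)c(OC)c(OC)c1 | intermediate
3 | 1-(2,3,4,6-tetramethoxyphenyl)ethanone (not isolated) | CC(=O)c1c(OC)cc(OC)c(OC)c1OC | intermediate
4 | 1-(2-hydroxy-3,4,6-trimethoxyphenyl)ethanone | CC(=O)c1c(OC)cc(OC)c(OC)c1O | intermediate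
5 | isovanillin (3-hydroxy-4-methoxybenzaldehyde) | COc1ccc(C=O)cc1O | starting material
6 | 3-(benzyloxy)-4-methoxybenzaldehyde | COc1ccc(C=O)cc1OCc1ccccc1 | intermediate
7 | 3-(benzyloxy)-4-methoxyphenyl formate (not isolated) | COc1ccc(OC=O)cc1OCc1ccccc1 | intermediate
8 | 3-(benzyloxy)-4-methoxyphenol | COc1ccc(O)cc1OCc1ccccc1 | intermediate
9 | 2,4-bis(benzyloxy)-1-methoxybenzene | COc1ccc(OCc2ccccc2)cc1OCc1ccccc1 | intermediate
10 | N-[2,4-bis(benzyloxy)-5-methoxybenzylidene]-N-methylmethanaminium chloride (not isolated) | COc1cc(C=[N+](C)C)c(OCc2ccccc2)cc1OCc1ccccc1.[Cl-] | intermediate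
11 | 2,4-bis(benzyloxy)-5-methoxybenzaldehyde | COc1cc(C=O)c(OCc2ccccc2)cc1OCc1ccccc1 | intermediate
12 | 3-[2,4-bis(benzyloxy)-5-methoxyphenyl]-3-hydroxy-1-(2-hydroxy-3,4,6-trimethoxyphenyl)propan-1-one (racemic aldol adduct, not isolated) | COc1cc(OC)c(C(=O)CC(O)c2cc(OC)c(OCc3ccccc3)cc2OCc2ccccc2)c(O)c1OC | intermediate
13 | (E)-3-[2,4-bis(benzyloxy)-5-methoxyphenyl]-1-(2-hydroxy-3,4,6-trimethoxyphenyl)prop-2-en-1-one | COc1cc(OC)c(C(=O)/C=C/c2cc(OC)c(OCc3ccccc3)cc2OCc2ccccc2)c(O)c1OC | intermediate
14 | 2-[2,4-bis(benzyloxy)-5-methoxyphenyl]-5,7,8-trimethoxychroman-4-one (racemic flavanone, not isolated) | COc1cc(OC)c2c(c1OC)OC(c1cc(OC)c(OCc3ccccc3)cc1OCc1ccccc1)CC2=O | intermediate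
15 | 2-[2,4-bis(benzyloxy)-5-methoxyphenyl]-5,7,8-trimethoxy-4H-chromen-4-one | COc1cc(OC)c2c(=O)cc(-c3cc(OC)c(OCc4ccccc4)cc3OCc3ccccc3)oc2c1OC | intermediate
16 | 2-[2,4-bis(benzyloxy)-5-methoxyphenyl]-2,3-epoxy-5,7,8-trimethoxychroman-4-one (racemic, cis-fused epoxide, not isolated) | COc1cc(OC)c2c(c1OC)OC1(c3cc(OC)c(OCc4ccccc4)cc3OCc3ccccc3)OC1C2=O | intermediate
17 | 2-[2,4-bis(benzyloxy)-5-methoxyphenyl]-3-hydroxy-5,7,8-trimethoxy-4H-chromen-4-one | COc1cc(OC)c2c(=O)c(O)c(-c3cc(OC)c(OCc4ccccc4)cc3OCc3ccccc3)oc2c1OC | intermediate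
18 | 2-(2,4-dihydroxy-5-methoxyphenyl)-3-hydroxy-5,7,8-trimethoxy-4H-chromen-4-one | COc1cc(OC)c2c(=O)c(O)c(-c3cc(OC)c(O)cc3O)oc2c1OC | intermediate
19 | 2-(2,4-dihydroxy-5-methoxyphenyl)-3,5-dihydroxy-7,8-dimethoxy-4H-chromen-4-one | COc1cc(-c2oc3c(OC)c(OC)cc(O)c3c(=O)c2O)c(O)cc1O | target

**Totals**
Total step count: 11.
Longest linear sequence: 9 steps (5 → 6 → 8 → 9 → 11 → 13 → 15 → 17 → 18 → 19). The A-ring branch (1 → 2 → 4) is 2 steps and joins at step 7.

**Three steps most likely to fail, with fallbacks**

Step 8 (I2/DMSO oxidative cyclisation). The risk is HI-mediated loss of benzyl or 5-O-methyl groups, or ring iodination of the electron-rich arenes, at 120 °C. The fallback sets out from chalcone 13 and separates ring closure from oxidation. Compound 13 is cyclised under mild base (NaOAc, EtOH, reflux) to the flavanone 14, which is isolated this time. Compound 14 is then dehydrogenated by hydride abstraction with DDQ in dioxane at reflux, with no iodine or HI present. The fallback returns to the route at flavone 15 and makes no compound outside the list (F0).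

Step 9 (DMDO epoxidation/isomerisation). The risk is slow epoxidation of the enone, which is twisted by the 2'-benzyloxy group, with competing oxidation of the trialkoxy B ring or the benzylic C–H bonds. The fallback sets out from flavone 15 and replaces electrophilic oxidation with a C3 metalation–borylation–oxidation sequence. LDA in THF at −78 °C lithiates C3, and B(OMe)3 traps the anion as dimethyl {2-[2,4-bis(benzyloxy)-5-methoxyphenyl]-5,7,8-trimethoxy-4-oxo-4H-chromen-3-yl}boronate F1. This is oxidised with H2O2/AcOH (0 °C → rt) to the 3-hydroxyflavone. The fallback returns to the route at compound 17.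

Step 11 (selective 5-O-demethylation of the free polyphenol). The risk is poor solubility of 18, further loss of the 8-OMe group, or acid-induced ring-opening isomerisation of the 5,7,8-pattern. The fallback sets out from the benzylated flavonol 17, which is soluble in CH2Cl2, and replaces hydrogenolysis plus AlCl3 with one low-temperature Lewis-acid global deprotection. BCl3 (excess) with pentamethylbenzene in CH2Cl2 at −78 → 0 °C removes both benzyl ethers, the benzyl cations being trapped by pentamethylbenzene. The same reagent cleaves only the carbonyl-chelated 5-O-methyl group. The fallback comes back to the route directly at target 19 and makes no compound outside the list (F0).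

**Further compounds**

F0 | step 8 | none | none
F1 | step 9 | dimethyl {2-[2,4-bis(benzyloxy)-5-methoxyphenyl]-5,7,8-trimethoxy-4-oxo-4H-chromen-3-yl}boronate | COB(OC)c1c(-c2cc(OC)c(OCc3ccccc3)cc2OCc2ccccc2)oc2c(OC)c(OC)cc(OC)c2c1=O
F0 | step 11 | none | none
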